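**Retrosynthetic overview**

1. Atom labels (germacrane numbering): ten-membered ring C1–C10 with the C3–O–C10 bridge; lactone C8–O–C12(=O)–C11=C7; C13 = CH2OAc on C11; C14 and C15 = methyls on C10 and C4.
2. Target ⇐ acetylation of C6–OH and C13–OH ⇐ C8=C9 by E1cB elimination ⇐ ring C (ten-membered) closed last at C8–C9 by an intramolecular vinylogous Mukaiyama aldol of the butenolide onto a C9 aldehyde.
3. Ring A (dihydrofuran, C3–O–C10) ⇐ gold-catalysed 5-endo cycloisomerisation of a C2≡C3 alkynol ⇐ acetylide + (S)-2-methylglycidyl silyl ether (C1–C2 bond; brings C9, C10, C14).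
4. Key C4–C5 bond ⇐ enantioselective Mukaiyama aldol between the enolsilane of a 3-acetylfuran (east fragment, from 3-furanmethanol) and methyl pyruvate, which sets C4; CBS reduction sets C6; Sharpless epoxidation sets C10.
5. Ring order: furan (bought, latent ring B) → butenolide ring B by silicon-directed peracid oxidation → ring A → ring C.

Assumption: silylating agents, the bis(oxazoline) ligand, the CBS catalyst and the Ohira–Bestmann reagent are bought, and the bridged ten-membered ring is taken to allow only the (8E), ring-cis C8=C9 alkene.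

Abbreviations: TBS = tert-butyldimethylsilyl, TES = triethylsilyl, TIPS = triisopropylsilyl, TMS = trimethylsilyl; Fur = 5-TBS-4-(TIPSOCH2)furan-3-yl; Bl = 5-oxo-4-(TIPSOCH2)-2,5-dihydrofuran-3-yl.

**Route**

Step 1
Reactants: 1 3-furanmethanol
Product: 2 tert-butyl(furan-3-ylmethoxy)dimethylsilane
Conditions: TBSCl, imidazole, DMF, rt
Reagents that add atoms: tert-butyldimethylsilyl chloride, CC(C)(C)[Si](C)(C)Cl
Why: Standard silylation of a primary alcohol, which installs the silyl group that is moved onto carbon in step 2.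

Step 2
Reactants: 2 tert-butyl(furan-3-ylmethoxy)dimethylsilane
Product: 4 [2-(tert-butyldimethylsilyl)furan-3-yl]methanol, via 2-lithiofuran 3 (not isolated)
Conditions: n-BuLi, HMPA, THF, −78 °C → rt; aq. NH4Cl
Reagents that add atoms: none
Why: Ortho-lithiation at the furan C2 followed by 1,4 O→C silyl migration (retro-Brook rearrangement) puts silicon on the carbon that later becomes the lactone carbonyl C12.

Step 3
Reactants: 4 [2-(tert-butyldimethylsilyl)furan-3-yl]methanol; 5 N-methoxy-N-methylacetamide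
Product: 7 1-[5-(tert-butyldimethylsilyl)-4-(hydroxymethyl)furan-3-yl]ethan-1-one, via dilithio species 6 (not isolated)
Conditions: n-BuLi (2.2 equiv), DME, 0 °C; then 5, −78 → 0 °C; aq. NH4Cl
Reagents that add atoms: none
Why: With C2 blocked by silicon the lithium alkoxide directs lithiation to C4, and Weinreb acylation of the aryllithium stops cleanly at the methyl ketone (C5, C6).

Step 4
Reactants: 7 1-[5-(tert-butyldimethylsilyl)-4-(hydroxymethyl)furan-3-yl]ethan-1-one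
Product: 8 1-(Fur)ethan-1-one, i.e. 1-[5-TBS-4-(TIPSOCH2)furan-3-yl]ethan-1-one
Conditions: TIPSCl, imidazole, DMF, rt
Reagents that add atoms: triisopropylsilyl chloride, CC(C)[Si](Cl)(C(C)C)C(C)C
Why: Silylation of the primary C13 alcohol with a robust group that is a poor leaving group in the later dienolate chemistry.

Step 5
Reactants: 8 1-(Fur)ethan-1-one
Product: 9 trimethyl{[1-(Fur)ethenyl]oxy}silane
Conditions: TMSOTf, Et3N, CH2Cl2, 0 °C
Reagents that add atoms: trimethylsilyl triflate, C[Si](C)(C)OS(=O)(=O)C(F)(F)F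
Why: Soft enolisation of the aryl methyl ketone gives the only possible enolsilane for the Mukaiyama aldol.

Step 6
Reactants: 9 trimethyl{[1-(Fur)ethenyl]oxy}silane; 10 methyl pyruvate
Product: 12 methyl (2S)-2-hydroxy-2-methyl-4-oxo-4-(Fur)butanoate, via trimethylsilyl ether 11 (not isolated)
Conditions: Cu(OTf)2 (10 mol%), (S,S)-tert-butyl-bis(oxazoline) ligand (11 mol%), THF, −78 °C; then 1 M HCl, THF
Reagents that add atoms: none
Why: Catalytic enantioselective Mukaiyama aldol (Evans pyruvate aldol) in which the pyruvate chelates the divalent copper–bis(oxazoline) complex and the enolsilane attacks the exposed si face, forming the C4–C5 bond and the (S)-tertiary carbinol C4.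

Step 7
Reactants: 12 methyl (2S)-2-hydroxy-2-methyl-4-oxo-4-(Fur)butanoate
Product: 13 methyl (2S)-2-methyl-4-oxo-4-(Fur)-2-(triethylsilyloxy)butanoate
Conditions: TESOTf, 2,6-lutidine, CH2Cl2, −78 °C
Reagents that add atoms: triethylsilyl triflate, CC[Si](CC)(CC)OS(=O)(=O)C(F)(F)F
Why: Silylation of the tertiary alcohol under non-basic conditions avoids retro-aldol cleavage and removes a directing hydroxyl before the reagent-controlled reduction.

Step 8
Reactants: 13 methyl (2S)-2-methyl-4-oxo-4-(Fur)-2-(triethylsilyloxy)butanoate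
Product: 14 methyl (2S,4S)-4-hydroxy-2-methyl-4-(Fur)-2-(triethylsilyloxy)butanoate
Conditions: (R)-2-methyl-CBS-oxazaborolidine (20 mol%), BH3·SMe2, THF, −20 °C; MeOH
Reagents that add atoms: none
Why: Corey–Bakshi–Shibata reduction of a heteroaryl alkyl ketone, in which the furyl group is the large substituent so the (R)-catalyst delivers hydride to give the (S)-carbinol C6.

Step 9
Reactants: 14 methyl (2S,4S)-4-hydroxy-2-methyl-4-(Fur)-2-(triethylsilyloxy)butanoate
Product: 15 methyl (2S,4S)-4-(TBSO)-2-methyl-4-(Fur)-2-(TESO)butanoate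
Conditions: crude 14, TBSOTf, 2,6-lutidine, CH2Cl2, −78 → 0 °C
Reagents that add atoms: tert-butyldimethylsilyl triflate, CC(C)(C)[Si](C)(C)OS(=O)(=O)C(F)(F)F
Why: Prompt silylation of the secondary alcohol forestalls γ-lactonisation onto the ester and protects C6–OH for the organometallic steps.

Step 10
Reactants: 15 methyl (2S,4S)-4-(TBSO)-2-methyl-4-(Fur)-2-(TESO)butanoate
Product: 16 (2S,4S)-4-(TBSO)-2-methyl-4-(Fur)-2-(TESO)butanal
Conditions: i-Bu2AlH (1.1 equiv), CH2Cl2, −78 °C; aq. potassium sodium tartrate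
Reagents that add atoms: none
Why: Partial reduction of an α-silyloxy ester stops at the aldehyde because the chelated tetrahedral aluminate is stable at −78 °C, and the quaternary α-carbon cannot epimerise.

Step 11
Reactants: 16 (2S,4S)-4-(TBSO)-2-methyl-4-(Fur)-2-(TESO)butanal; 17 dimethyl (1-diazo-2-oxopropyl)phosphonate
Product: 18 (3S,5S)-5-(TBSO)-3-methyl-5-(Fur)-3-(TESO)pent-1-yne
Conditions: K2CO3, MeOH, 0 °C → rt
Reagents that add atoms: none
Why: Ohira–Bestmann (Seyferth–Gilbert) homologation of a non-enolisable aldehyde gives the terminal alkyne C2≡C3 under mild base.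

Step 12
Reactants: 19 2-methylprop-2-en-1-ol (methallyl alcohol)
Product: 20 [(2R)-2-methyloxiran-2-yl]methanol
Conditions: Ti(OiPr)4 (5 mol%), D-(−)-diisopropyl tartrate (6 mol%), t-BuOOH, 4 Å MS, CH2Cl2, −20 °C
Reagents that add atoms: tert-butyl hydroperoxide, CC(C)(C)OO
Why: Sharpless asymmetric epoxidation, in which the D-(−)-tartrate catalyst delivers oxygen to the face that gives the (R)-epoxy alcohol and so sets C10.

Step 13
Reactants: 20 [(2R)-2-methyloxiran-2-yl]methanol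
Product: 21 triethyl{[(2S)-2-methyloxiran-2-yl]methoxy}silane
Conditions: TESCl, imidazole, CH2Cl2, 0 °C
Reagents that add atoms: triethylsilyl chloride, CC[Si](CC)(CC)Cl
Why: Silylation of the primary alcohol (the descriptor changes only through CIP priorities) gives the most fluoride-labile silyl ether of the route, at C9.

Step 14
Reactants: 18 (3S,5S)-5-(TBSO)-3-methyl-5-(Fur)-3-(TESO)pent-1-yne; 21 triethyl{[(2S)-2-methyloxiran-2-yl]methoxy}silane
Product: 23 (2S,6S,8S)-8-(TBSO)-2,6-dimethyl-8-(Fur)-1,6-bis(TESO)oct-4-yn-2-ol, via lithium acetylide 22 (not isolated)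
Conditions: n-BuLi, THF, −78 °C; BF3·OEt2; then 21 (1.5 equiv), −78 °C; aq. NaHCO3
Reagents that add atoms: none
Why: Yamaguchi-type BF3-assisted opening of the epoxide by the acetylide at the unhindered CH2 (C1) forms C1–C2 and frees the tertiary C10–OH without touching the stereocentre.

Step 15
Reactants: 23 (2S,6S,8S)-8-(TBSO)-2,6-dimethyl-8-(Fur)-1,6-bis(TESO)oct-4-yn-2-ol
Product: 25 4-[(1S,3S,7S)-1-(TBSO)-7-hydroxy-3,7-dimethyl-3,8-bis(TESO)oct-4-yn-1-yl]-3-(TIPSOCH2)furan-2(5H)-one, via 2-silyloxyfuran 24 (not isolated)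
Conditions: AcOOH, NaOAc, CH2Cl2, 0 °C; then Et3N (cat.)
Reagents that add atoms: peracetic acid, CC(=O)OO
Why: Kuwajima-type peracid oxidation of a 2-silylfuran, in which ipso attack and C→O silyl shift make the silicon-bearing carbon the lactone carbonyl C12 and leave C8 as CH2.

Step 16
Reactants: 25 4-[(1S,3S,7S)-1-(TBSO)-7-hydroxy-3,7-dimethyl-3,8-bis(TESO)oct-4-yn-1-yl]-3-(TIPSOCH2)furan-2(5H)-one
Product: 26 4-{(1S,3S)-1-(TBSO)-3-[(5S)-5-methyl-5-(TESOCH2)-4,5-dihydrofuran-2-yl]-3-(TESO)butyl}-3-(TIPSOCH2)furan-2(5H)-one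
Conditions: (Ph3P)AuCl (5 mol%), AgOTf (5 mol%), 4 Å MS, THF, rt; Et3N quench; Et3N-deactivated silica
Reagents that add atoms: none
Why: Gold-catalysed 5-endo-dig hydroalkoxylation (cycloisomerisation) of the homopropargylic tertiary alcohol gives ring A with the C2=C3 enol ether as the only possible regiochemistry, the C9 oxygen being masked to prevent exo attack.

Step 17
Reactants: 26 4-{(1S,3S)-1-(TBSO)-3-[(5S)-5-methyl-5-(TESOCH2)-4,5-dihydrofuran-2-yl]-3-(TESO)butyl}-3-(TIPSOCH2)furan-2(5H)-one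
Product: 27 4-{(1S,3S)-1-(TBSO)-3-[(5S)-5-(hydroxymethyl)-5-methyl-4,5-dihydrofuran-2-yl]-3-(TESO)butyl}-3-(TIPSOCH2)furan-2(5H)-one
Conditions: Bu4NF/AcOH (1:1, 1.2 equiv), THF, 0 °C
Reagents that add atoms: none
Why: Buffered fluoride desilylation removes the primary TES ether far faster than the tertiary TES, secondary TBS and primary TIPS ethers, and the acid-free medium spares the enol ether.

Step 18
Reactants: 27 4-{(1S,3S)-1-(TBSO)-3-[(5S)-5-(hydroxymethyl)-5-methyl-4,5-dihydrofuran-2-yl]-3-(TESO)butyl}-3-(TIPSOCH2)furan-2(5H)-one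
Product: 28 (2S)-5-[(2S,4S)-4-(TBSO)-4-(Bl)-2-(TESO)butan-2-yl]-2-methyl-2,3-dihydrofuran-2-carbaldehyde
Conditions: SO3·pyridine, DMSO, i-Pr2NEt, CH2Cl2, 0 °C
Reagents that add atoms: none
Why: Parikh–Doering oxidation is non-acidic and gives a non-enolisable α-alkoxy aldehyde (C9) without harming the enol ether.

Step 19
Reactants: 28 (2S)-5-[(2S,4S)-4-(TBSO)-4-(Bl)-2-(TESO)butan-2-yl]-2-methyl-2,3-dihydrofuran-2-carbaldehyde
Product: 30 (4S,6S,10S)-6,9-bis(TBSO)-3,10-epoxy-4-(TESO)-13-(TIPSO)germacra-2,7(11)-dien-12,8-olide (C8/C9 diastereomer mixture), via silyloxyfuran aldehyde 29 (not isolated)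
Conditions: TBSOTf (2.5 equiv), i-Pr2NEt (5 equiv), CH2Cl2 (1 mM, slow addition of 28), −78 → 0 °C
Reagents that add atoms: tert-butyldimethylsilyl triflate, CC(C)(C)[Si](C)(C)OS(=O)(=O)C(F)(F)F
Why: Silylative intramolecular vinylogous Mukaiyama aldol, in which the in-situ 2-silyloxyfuran attacks the silyl-activated aldehyde through its γ-carbon C8 and silyl transfer makes the closure irreversible; the new C8 and C9 centres form as a mixture and are erased in step 20.

Step 20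
Reactants: 30 macrocyclic aldol silyl ether
Product: 31 (4S,6S,8E,10S)-6-(TBSO)-3,10-epoxy-4-(TESO)-13-(TIPSO)germacra-2,7(11),8-trien-12,8-olide
Conditions: DBU (3 equiv), CH2Cl2, 0 °C → rt
Reagents that add atoms: none
Why: E1cB elimination of silanolate through the furanolate gives the γ-ylidene butenolide, with the bridged ten-membered ring enforcing the ring-cis (8E) alkene and the extended conjugation favouring loss of the C9 rather than the C13 silyloxy group.

Step 21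
Reactants: 31 (4S,6S,8E,10S)-6-(TBSO)-3,10-epoxy-4-(TESO)-13-(TIPSO)germacra-2,7(11),8-trien-12,8-olide
Product: 32 (4S,6S,8E,10S)-3,10-epoxy-4,6,13-trihydroxygermacra-2,7(11),8-trien-12,8-olide
Conditions: Bu4NF/AcOH (1:1, excess), THF, 0 °C → rt
Reagents that add atoms: none
Why: Global fluoride desilylation under buffered, acid-free conditions keeps the enol ether and the enol lactone intact (direct translactonisation by C6–OH is blocked because it would need a bridgehead alkene).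

Step 22
Reactants: 32 (4S,6S,8E,10S)-3,10-epoxy-4,6,13-trihydroxygermacra-2,7(11),8-trien-12,8-olide
Product: 33 (4S,6S,8E,10S)-6,13-diacetoxy-3,10-epoxy-4-hydroxygermacra-2,7(11),8-trien-12,8-olide (CNP0144020.1)
Conditions: Ac2O, pyridine, DMAP (cat.), CH2Cl2, 0 °C
Reagents that add atoms: acetic anhydride, CC(=O)OC(C)=O
Why: Chemoselective acetylation of the primary and secondary alcohols; the tertiary C4–OH does not react under these mild conditions.

**Compound list**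

1 | 3-furanmethanol | OCc1ccoc1 | starting material
2 | tert-butyl(furan-3-ylmethoxy)dimethylsilane | CC(C)(C)[Si](C)(C)OCc1ccoc1 | intermediate
3 | {3-[(TBSO)methyl]furan-2-yl}lithium | [Li]c1occc1CO[Si](C)(C)C(C)(C)C | intermediate (not isolated)
4 | [2-(tert-butyldimethylsilyl)furan-3-yl]methanol | OCc1ccoc1[Si](C)(C)C(C)(C)C | intermediate
5 | N-methoxy-N-methylacetamide | CC(=O)N(C)OC | starting material
6 | lithium [2-TBS-4-lithiofuran-3-yl]methanolate | [Li]OCc1c([Li])coc1[Si](C)(C)C(C)(C)C | intermediate (not isolated)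
7 | 1-[5-TBS-4-(hydroxymethyl)furan-3-yl]ethan-1-one | CC(=O)c1coc([Si](C)(C)C(C)(C)C)c1CO | intermediate
8 | 1-[5-TBS-4-(TIPSOCH2)furan-3-yl]ethan-1-one | CC(=O)c1coc([Si](C)(C)C(C)(C)C)c1CO[Si](C(C)C)(C(C)C)C(C)C | intermediate
9 | trimethyl{[1-(Fur)ethenyl]oxy}silane | C=C(O[Si](C)(C)C)c1coc([Si](C)(C)C(C)(C)C)c1CO[Si](C(C)C)(C(C)C)C(C)C | intermediate
10 | methyl pyruvate | CC(=O)C(=O)OC | starting material
11 | methyl (2S)-2-methyl-4-oxo-4-(Fur)-2-(trimethylsilyloxy)butanoate | COC(=O)[C@@](C)(O[Si](C)(C)C)CC(=O)c1coc([Si](C)(C)C(C)(C)C)c1CO[Si](C(C)C)(C(C)C)C(C)C | intermediate (not isolated)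
12 | methyl (2S)-2-hydroxy-2-methyl-4-oxo-4-(Fur)butanoate | COC(=O)[C@@](C)(O)CC(=O)c1coc([Si](C)(C)C(C)(C)C)c1CO[Si](C(C)C)(C(C)C)C(C)C | intermediate
13 | methyl (2S)-2-methyl-4-oxo-4-(Fur)-2-(triethylsilyloxy)butanoate | COC(=O)[C@@](C)(O[Si](CC)(CC)CC)CC(=O)c1coc([Si](C)(C)C(C)(C)C)c1CO[Si](C(C)C)(C(C)C)C(C)C | intermediate
14 | methyl (2S,4S)-4-hydroxy-2-methyl-4-(Fur)-2-(triethylsilyloxy)butanoate | COC(=O)[C@@](C)(O[Si](CC)(CC)CC)C[C@H](O)c1coc([Si](C)(C)C(C)(C)C)c1CO[Si](C(C)C)(C(C)C)C(C)C | intermediate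
15 | methyl (2S,4S)-4-(TBSO)-2-methyl-4-(Fur)-2-(TESO)butanoate | COC(=O)[C@@](C)(O[Si](CC)(CC)CC)C[C@H](O[Si](C)(C)C(C)(C)C)c1coc([Si](C)(C)C(C)(C)C)c1CO[Si](C(C)C)(C(C)C)C(C)C | intermediate
16 | (2S,4S)-4-(TBSO)-2-methyl-4-(Fur)-2-(TESO)butanal | O=C[C@@](C)(O[Si](CC)(CC)CC)C[C@H](O[Si](C)(C)C(C)(C)C)c1coc([Si](C)(C)C(C)(C)C)c1CO[Si](C(C)C)(C(C)C)C(C)C | intermediate
17 | dimethyl (1-diazo-2-oxopropyl)phosphonate | CC(=O)C(=[N+]=[N-])P(=O)(OC)OC | starting material
18 | (3S,5S)-5-(TBSO)-3-methyl-5-(Fur)-3-(TESO)pent-1-yne | C#C[C@@](C)(O[Si](CC)(CC)CC)C[C@H](O[Si](C)(C)C(C)(C)C)c1coc([Si](C)(C)C(C)(C)C)c1CO[Si](C(C)C)(C(C)C)C(C)C | intermediate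
19 | 2-methylprop-2-en-1-ol | CC(=C)CO | starting material
20 | [(2R)-2-methyloxiran-2-yl]methanol | OC[C@]1(C)CO1 | intermediate
21 | triethyl{[(2S)-2-methyloxiran-2-yl]methoxy}silane | CC[Si](CC)(CC)OC[C@]1(C)CO1 | intermediate
22 | lithium acetylide of 18 | [Li]C#C[C@@](C)(O[Si](CC)(CC)CC)C[C@H](O[Si](C)(C)C(C)(C)C)c1coc([Si](C)(C)C(C)(C)C)c1CO[Si](C(C)C)(C(C)C)C(C)C | intermediate (not isolated)
23 | (2S,6S,8S)-8-(TBSO)-2,6-dimethyl-8-(Fur)-1,6-bis(TESO)oct-4-yn-2-ol | CC[Si](CC)(CC)OC[C@@](C)(O)CC#C[C@@](C)(O[Si](CC)(CC)CC)C[C@H](O[Si](C)(C)C(C)(C)C)c1coc([Si](C)(C)C(C)(C)C)c1CO[Si](C(C)C)(C(C)C)C(C)C | intermediate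
24 | 2-(TBSO)furan isomer of 23 (silyl moved from C to O) | CC[Si](CC)(CC)OC[C@@](C)(O)CC#C[C@@](C)(O[Si](CC)(CC)CC)C[C@H](O[Si](C)(C)C(C)(C)C)c1coc(O[Si](C)(C)C(C)(C)C)c1CO[Si](C(C)C)(C(C)C)C(C)C | intermediate (not isolated)
25 | 4-[(1S,3S,7S)-1-(TBSO)-7-hydroxy-3,7-dimethyl-3,8-bis(TESO)oct-4-yn-1-yl]-3-(TIPSOCH2)furan-2(5H)-one | CC[Si](CC)(CC)OC[C@@](C)(O)CC#C[C@@](C)(O[Si](CC)(CC)CC)C[C@H](O[Si](C)(C)C(C)(C)C)C1=C(CO[Si](C(C)C)(C(C)C)C(C)C)C(=O)OC1 | intermediate
26 | 4-{(1S,3S)-1-(TBSO)-3-[(5S)-5-methyl-5-(TESOCH2)-4,5-dihydrofuran-2-yl]-3-(TESO)butyl}-3-(TIPSOCH2)furan-2(5H)-one | CC[Si](CC)(CC)OC[C@]1(C)CC=C(O1)[C@@](C)(O[Si](CC)(CC)CC)C[C@H](O[Si](C)(C)C(C)(C)C)C2=C(CO[Si](C(C)C)(C(C)C)C(C)C)C(=O)OC2 | intermediate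
27 | 4-{(1S,3S)-1-(TBSO)-3-[(5S)-5-(hydroxymethyl)-5-methyl-4,5-dihydrofuran-2-yl]-3-(TESO)butyl}-3-(TIPSOCH2)furan-2(5H)-one | OC[C@]1(C)CC=C(O1)[C@@](C)(O[Si](CC)(CC)CC)C[C@H](O[Si](C)(C)C(C)(C)C)C2=C(CO[Si](C(C)C)(C(C)C)C(C)C)C(=O)OC2 | intermediate
28 | (2S)-5-[(2S,4S)-4-(TBSO)-4-(Bl)-2-(TESO)butan-2-yl]-2-methyl-2,3-dihydrofuran-2-carbaldehyde | O=C[C@]1(C)CC=C(O1)[C@@](C)(O[Si](CC)(CC)CC)C[C@H](O[Si](C)(C)C(C)(C)C)C2=C(CO[Si](C(C)C)(C(C)C)C(C)C)C(=O)OC2 | intermediate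
29 | 2-(TBSO)furan form of 28 | O=C[C@]1(C)CC=C(O1)[C@@](C)(O[Si](CC)(CC)CC)C[C@H](O[Si](C)(C)C(C)(C)C)c2coc(O[Si](C)(C)C(C)(C)C)c2CO[Si](C(C)C)(C(C)C)C(C)C | intermediate (not isolated)
30 | (4S,6S,10S)-6,9-bis(TBSO)-3,10-epoxy-4-(TESO)-13-(TIPSO)germacra-2,7(11)-dien-12,8-olide, C8/C9 mixture | O=C1OC2C(O[Si](C)(C)C(C)(C)C)[C@]3(C)CC=C(O3)[C@@](C)(O[Si](CC)(CC)CC)C[C@H](O[Si](C)(C)C(C)(C)C)C2=C1CO[Si](C(C)C)(C(C)C)C(C)C | intermediate
31 | (4S,6S,8E,10S)-6-(TBSO)-3,10-epoxy-4-(TESO)-13-(TIPSO)germacra-2,7(11),8-trien-12,8-olide | O=C1O/C2=C/[C@]3(C)CC=C(O3)[C@@](C)(O[Si](CC)(CC)CC)C[C@H](O[Si](C)(C)C(C)(C)C)C2=C1CO[Si](C(C)C)(C(C)C)C(C)C | intermediate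
32 | (4S,6S,8E,10S)-3,10-epoxy-4,6,13-trihydroxygermacra-2,7(11),8-trien-12,8-olide | O=C1O/C2=C/[C@]3(C)CC=C(O3)[C@@](C)(O)C[C@H](O)C2=C1CO | intermediate
33 | (4S,6S,8E,10S)-6,13-diacetoxy-3,10-epoxy-4-hydroxygermacra-2,7(11),8-trien-12,8-olide | CC(=O)OCC1=C2/C(=C\[C@]3(C)CC=C(O3)[C@@](C)(O)C[C@@H]2OC(C)=O)OC1=O | target

**Step count and risks**

Total steps: 22. Longest linear sequence: 20 steps (steps 1–11 and 14–22, from 3-furanmethanol); the west fragment takes 2 steps (12–13).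

Most likely to fail, first: step 19. Closing a strained, bridged ten-membered ring by an aldol is the least precedented step, and the enol ether must survive a silyl triflate. Fallback, setting out from 25 and coming back at 31: close ring A as a saturated ketal so that C3 is sp3 during ring closure, and make the bridgehead enol ether last. Treating 25 with (Ph3P)AuCl/AgOTf in MeOH–CH2Cl2 (cycloisomerisation with methanol addition), then PPTS in the same pot, gives the methyl ketal alcohol F1; the ketal tolerates the acid that removes the primary TES ether, so no fluoride selectivity is needed. Oxidation with SO3·pyridine/DMSO/i-Pr2NEt gives the ketal aldehyde F2. Ring C is then closed through the lithium dienolate (LiN(SiMe3)2, THF, −78 °C, 1 mM), the aldolate is trapped with Ac2O and eliminated with DBU to the macrocyclic ylidene ketal F3. Finally TMSOTf/i-Pr2NEt (CH2Cl2, −20 °C) eliminates methanol from the ketal to give 31.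

Second: step 15. The peracid oxidation is best known for trimethylsilyl furans, and the acetic acid present may attack the primary TES ether. Fallback, setting out from 23 and coming back at 25: photo-oxygenation of the silylfuran (O2, hν, tetraphenylporphyrin, CH2Cl2, −78 °C) gives, through the same silicon-controlled regiochemistry, the γ-hydroxybutenolide F4 (OH on C8). NaBH4 in MeOH at 0 °C reduces its open-chain aldehyde form, and the hydroxy acid relactonises on mild acidic work-up to 25.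

Third: step 8. The furyl ketone is flanked by an ortho substituent and a bulky β-quaternary chain, so catalyst control may be incomplete. Fallback, setting out from 13 and coming back at 14: reduce without a chiral reagent (NaBH4, MeOH, −20 °C), separate 14 from its (2S,4R)-epimer F5 by chromatography, and correct F5 by Mitsunobu inversion with chloroacetic acid (DIAD, PPh3, toluene, 0 °C) to the (2S,4S)-chloroacetate F6. Neutral cleavage with thiourea/NaHCO3 in EtOH then gives 14, which is silylated at once as in step 9.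

**Further compounds**

F1 | step 19 | C3 methyl ketal of ring A with free C9–OH: 4-{(1S,3S)-1-(TBSO)-3-[(5S)-5-(hydroxymethyl)-2-methoxy-5-methyltetrahydrofuran-2-yl]-3-(TESO)butyl}-3-(TIPSOCH2)furan-2(5H)-one (C3 epimers) | OC[C@]1(C)CCC(OC)(O1)[C@@](C)(O[Si](CC)(CC)CC)C[C@H](O[Si](C)(C)C(C)(C)C)C2=C(CO[Si](C(C)C)(C(C)C)C(C)C)C(=O)OC2
F2 | step 19 | corresponding ketal aldehyde: (2S)-5-[(2S,4S)-4-(TBSO)-4-(Bl)-2-(TESO)butan-2-yl]-5-methoxy-2-methyltetrahydrofuran-2-carbaldehyde | O=C[C@]1(C)CCC(OC)(O1)[C@@](C)(O[Si](CC)(CC)CC)C[C@H](O[Si](C)(C)C(C)(C)C)C2=C(CO[Si](C(C)C)(C(C)C)C(C)C)C(=O)OC2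
F3 | step 19 | macrocyclic ylidene butenolide as C3 methyl ketal: (4S,6S,8E,10S)-6-(TBSO)-3,10-epoxy-3-methoxy-4-(TESO)-13-(TIPSO)germacra-7(11),8-dien-12,8-olide | O=C1O/C2=C/[C@]3(C)CCC(OC)(O3)[C@@](C)(O[Si](CC)(CC)CC)C[C@H](O[Si](C)(C)C(C)(C)C)C2=C1CO[Si](C(C)C)(C(C)C)C(C)C
F4 | step 15 | γ-hydroxybutenolide: 5-hydroxy-4-[(1S,3S,7S)-1-(TBSO)-7-hydroxy-3,7-dimethyl-3,8-bis(TESO)oct-4-yn-1-yl]-3-(TIPSOCH2)furan-2(5H)-one (lactol epimers) | CC[Si](CC)(CC)OC[C@@](C)(O)CC#C[C@@](C)(O[Si](CC)(CC)CC)C[C@H](O[Si](C)(C)C(C)(C)C)C1=C(CO[Si](C(C)C)(C(C)C)C(C)C)C(=O)OC1O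
F5 | step 8 | methyl (2S,4R)-4-hydroxy-2-methyl-4-(Fur)-2-(triethylsilyloxy)butanoate | COC(=O)[C@@](C)(O[Si](CC)(CC)CC)C[C@@H](O)c1coc([Si](C)(C)C(C)(C)C)c1CO[Si](C(C)C)(C(C)C)C(C)C
F6 | step 8 | methyl (2S,4S)-4-(chloroacetoxy)-2-methyl-4-(Fur)-2-(triethylsilyloxy)butanoate | COC(=O)[C@@](C)(O[Si](CC)(CC)CC)C[C@H](OC(=O)CCl)c1coc([Si](C)(C)C(C)(C)C)c1CO[Si](C(C)C)(C(C)C)C(C)C
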